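The synthesis rests on disconnecting the O16–C3 bond of the oxepane (ring D: C1, C2, C3, O16, C16, C15, C14). C3 is the fully substituted carbon that ring D shares with the oxonane (ring C). In one operation a cobalt-hydride hydrogen-atom transfer/radical–polar crossover acts on oxonene 22 (three rings, C3=C4 alkene, free ketone, acetate). It adds H to C4 and adds the C16 hydroxyl to C3. The trans C1–C14 junction holds that hydroxyl over one face of C3. The last ring closes, the quaternary centre is set, the metathesis alkene disappears and the target results. Earlier, O16 is parked on C2 as a temporary tetrahydropyran acetal that differentiates two aldehydes. Overall, C3 is inserted into that C2–O16 bond.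

Key step: step 14

Numbering used for all compounds:
- Ring A (cyclohexane) is C1, C10, C11, C12, C13, C14.
- Ring B (tetrahydrofuran) is C1, C2, O, C9, C10.
- Ring C (oxonane) is C2 to C9 plus the same O.
- Ring D (oxepane) is C1, C2, C3, O16, C16, C15, C14.
- C11 bears the acetate. C3, C12 and C15 each bear a methyl group. C7 is the ketone.
- The "convex face" of ring A is the face that carries H1 and H10.

Remark on the chemistry: C12 of 9 and 10 and the anomeric carbon C9 of 17 should form as mixtures. These centres are erased in the next event and are left undefined in the SMILES.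

Step 1
Reactants: 1 (S)-3-bromo-2-methylpropan-1-ol
Product: 2 (S)-(3-bromo-2-methylpropoxy)(tert-butyl)dimethylsilane
Conditions: t-BuMe2SiCl, imidazole, CH2Cl2, rt
Reagents that add atoms: tert-butyldimethylsilyl chloride CC(C)(C)[Si](C)(C)Cl
Why: Routine silyl ether formation on a primary alcohol; the C15 stereocentre is bought with 1 and is not touched.

Step 2
Reactants: 2 (S)-(3-bromo-2-methylpropoxy)(tert-butyl)dimethylsilane
Product: 4 (R)-4-[(tert-butyldimethylsilyl)oxy]-3-methylbutanal, via Grignard reagent 3 (not isolated)
Conditions: Mg, THF, reflux; DMF, 0 °C; aq NH4Cl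
Reagents that add atoms: N,N-dimethylformamide CN(C)C=O; magnesium [Mg] (held only in 3)
Why: Grignard formation followed by formylation with DMF (Bouveault aldehyde synthesis) adds the future C1 as an aldehyde carbon, and the oxygen sits too far from the carbanion for β-elimination.

Step 3
Reactants: 4 (R)-4-[(tert-butyldimethylsilyl)oxy]-3-methylbutanal; 5 but-3-en-2-one
Product: 6 (S)-2-[(R)-1-[(tert-butyldimethylsilyl)oxy]propan-2-yl]-5-oxohexanal
Conditions: (S)-2-[methoxy(diphenyl)methyl]pyrrolidine (5 mol %), ethyl 3,4-dihydroxybenzoate (20 mol %), neat, 4 °C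
Reagents that add atoms: none
Why: Enamine-catalysed asymmetric Michael addition of an aldehyde to a vinyl ketone, in which the diarylmethyl group of the (S)-pyrrolidine shields one face of the E-enamine so that the catalyst, not the neighbouring C15 centre, sets C14 as (S).

Step 4
Reactants: 6 (S)-2-[(R)-1-[(tert-butyldimethylsilyl)oxy]propan-2-yl]-5-oxohexanal
Product: 7 (R)-4-[(R)-1-[(tert-butyldimethylsilyl)oxy]propan-2-yl]cyclohex-2-en-1-one
Conditions: LiOH, i-PrOH, rt
Reagents that add atoms: none
Why: Intramolecular aldol condensation (the ring-closing half of a Robinson annulation) closes ring A between C1 and C10 under a base mild enough to leave the α-branched centre C14 intact.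

Step 5
Reactants: 7 (R)-4-[(R)-1-[(tert-butyldimethylsilyl)oxy]propan-2-yl]cyclohex-2-en-1-one
Product: 8 cyclobutene ketone (cis-bicyclo[4.2.0]oct-7-en-2-one; C2=C9 bridge anti to the C14 side chain)
Conditions: HC≡CH (saturated), hν (medium-pressure mercury lamp, Pyrex), CH2Cl2, −78 °C, stopped before full conversion
Reagents that add atoms: acetylene C#C
Why: Enone–alkyne [2+2] photocycloaddition through the enone triplet: the four-membered ring can only be cis-fused, and acetylene should add to the face of C1=C10 opposite the adjacent C14 side chain, which sets C1 and C10 (H1 and H10 cis, C2 trans to C15).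

Step 6
Reactants: 8 cyclobutene ketone
Product: 11 C12 methylene ketone, via Mannich base 9 (not isolated), via ammonium iodide 10 (not isolated)
Conditions: LiN(i-Pr)2, THF, −78 °C; [CH2=NMe2]I, −78 °C to rt; MeI, Et2O; aq NaHCO3, CH2Cl2
Reagents that add atoms: N,N-dimethylmethyleneiminium iodide C=[N+](C)C.[I-]; iodomethane CI (held only in 10)
Why: Kinetic deprotonation at the C12 methylene (not at the ring-fusion C10–H), Mannich reaction with the iminium salt, quaternisation and Hofmann-type elimination (Eschenmoser methylenation) bring in the C12 methyl carbon at low temperature, so that the cyclobutene alkene does not move into conjugation.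

Step 7
Reactants: 11 C12 methylene ketone
Product: 14 C11 alcohol (OH-11 and CH3-12 cis on the concave face), via lithium enolate 12 (not isolated), via methyl ketone 13 (not isolated)
Conditions: LiBH(s-Bu)3 (1.05 equiv), THF, −78 °C; 2,6-di-tert-butylphenol (1.1 equiv), −78 °C; LiBH(s-Bu)3 (1.5 equiv), −78 °C; H2O
Reagents that add atoms: none
Why: Conjugate hydride addition to the s-cis enone gives the regiodefined enolate 12, and the bulky phenol and then the bulky hydride both approach from the convex face, which places CH3-12 and O-11 cis on the concave face and reduces the epimerisable ketone 13 as soon as it forms.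

Step 8
Reactants: 14 C11 alcohol
Product: 15 C11 acetate
Conditions: Ac2O, DMAP, pyridine, rt
Reagents that add atoms: acetic anhydride CC(=O)OC(C)=O
Why: DMAP-catalysed acylation of the hindered secondary alcohol installs the acetate of the target, which also keeps O-11 out of the acetal formation of step 9.

Step 9
Reactants: 15 C11 acetate
Product: 17 tricyclic bis-acetal (C2 tied to O16 and to the ring B oxygen; C9 methyl acetal), via dialdehyde 16 (not isolated)
Conditions: O3, CH2Cl2–MeOH, −78 °C; Me2S; then p-TsOH·H2O (cat.), MeOH, rt
Reagents that add atoms: ozone [O-][O+]=O; methanol CO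
Why: Ozonolysis of the only alkene unveils C2 and C9 as a cis-dialdehyde, and acid methanolysis removes the silyl group and equilibrates everything to the most stable bis-acetal, in which the C16 hydroxyl can reach only C2 (six-membered ring on the trans-diequatorial C1–C14 bond), so that the two aldehydes become chemically different.

Step 10
Reactants: 18 hex-5-en-2-one
Product: 19 2-(trimethylsilyloxy)hexa-1,5-diene
Conditions: LiN(i-Pr)2, THF, −78 °C; Me3SiCl
Reagents that add atoms: chlorotrimethylsilane C[Si](C)(C)Cl
Why: Kinetic enolisation of the methyl ketone on its CH3 side and O-silylation give the terminal silyl enol ether.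

Step 11
Reactants: 17 tricyclic bis-acetal; 19 2-(trimethylsilyloxy)hexa-1,5-diene
Product: 20 C9-alkylated acetal ketone (C9–CH2C(O)CH2CH2CH=CH2; C2 acetal intact)
Conditions: Me3SiOTf (0.1 equiv), CH2Cl2, −78 °C
Reagents that add atoms: none
Why: Mukaiyama-type aldol reaction of an acetal: only the exocyclic methoxy group at C9 can leave for good (the tethered O16 recloses), and the silyl enol ether attacks the ring B oxocarbenium ion from its convex face, anti to C11 on C10, which sets C9 as (S).

Step 12
Reactants: 20 C9-alkylated acetal ketone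
Product: 21 diene alcohol (C2 isopropenyl; free C16 hydroxyl)
Conditions: K[CH2=C(CH3)BF3], BF3·OEt2, MeCN–CH2Cl2, −40 to 0 °C; aq NaHCO3
Reagents that add atoms: potassium isopropenyltrifluoroborate [K+].C=C(C)[B-](F)(F)F
Why: Lewis-acid-mediated alkenyl transfer from an organotrifluoroborate to an acetal-derived oxocarbenium ion: BF3 binds the less hindered O16, the five-membered oxocarbenium ion forms, and the isopropenyl group should enter from the convex face, anti to the departing O16 and to C14, which sets C2 as (S) and frees the C16 hydroxyl.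

Step 13
Reactants: 21 diene alcohol
Product: 22 tricyclic (Z)-oxonene alcohol (C3=C4)
Conditions: second-generation Hoveyda–Grubbs catalyst RuCl2(SIMes)(=CH-C6H4-2-O-i-Pr) (10 mol %), 1,4-benzoquinone (cat.), toluene (1 mM), 80 °C
Reagents that add atoms: none
Why: Ring-closing metathesis starts at the monosubstituted alkene and closes onto the isopropenyl group; the cis-2,5 arrangement on ring B holds both arms on one face, and the nine-membered ring can only take up the Z alkene.

Step 14
Reactants: 22 tricyclic (Z)-oxonene alcohol
Product: 23 target CNP0288436.2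
Conditions: [N,N'-bis(3,5-di-tert-butylsalicylidene)-1,2-cyclohexanediaminato]cobalt, C36H52CoN2O2 (5 mol %), N-fluoro-2,4,6-trimethylpyridinium triflate, PhSiH3, PhCF3, rt
Reagents that add atoms: none
Why: The divalent cobalt complex is oxidised by the N-fluoropyridinium salt and turned by the silane into a trivalent cobalt hydride, which transfers a hydrogen atom to the less substituted alkene carbon C4; the tertiary C3 radical is captured by cobalt on the open face of ring C and oxidised to a tetravalent alkylcobalt (a masked C3 cation), which the C16 hydroxyl displaces from the rear. The closest known reaction type is the cobalt-catalysed Mukaiyama-type (hydrogen-atom transfer, radical–polar crossover) intramolecular hydroalkoxylation of unactivated alkenols to cyclic ethers. Ring D closes in a 7-exo mode (O16 to C3, C4 stays outside the new ring) and no other ring is formed. The only new stereocentre, C3, is controlled by the tether: ring C forces C4 to point under ring B (anti to H2), the trans-diequatorial C1–C14 junction holds O16 on the C1 side of trigonal C3, and bulky cobalt takes the opposite face, so O16 can bond only where the methyl group is left outside, which is the (S) configuration of the target. The step needs Markovnikov regioselectivity (tertiary versus secondary radical), chemoselectivity (22 holds a single alkene, and ketone and acetate are inert under these neutral conditions) and a preference for O16 over the C7 carbonyl oxygen and over proton loss, which the pre-organised seven-membered transition state and the non-nucleophilic medium should secure.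

Compound list
1 | (S)-3-bromo-2-methylpropan-1-ol | BrC[C@@H](C)CO | starting material
2 | (S)-(3-bromo-2-methylpropoxy)(tert-butyl)dimethylsilane | BrC[C@@H](C)CO[Si](C)(C)C(C)(C)C | intermediate
3 | Grignard reagent of 2, {3-[(tert-butyldimethylsilyl)oxy]-2-methylpropyl}magnesium bromide | Br[Mg]C[C@@H](C)CO[Si](C)(C)C(C)(C)C | intermediate
4 | (R)-4-[(tert-butyldimethylsilyl)oxy]-3-methylbutanal | O=CC[C@@H](C)CO[Si](C)(C)C(C)(C)C | intermediate
5 | but-3-en-2-one | C=CC(C)=O | starting material
6 | (S)-2-[(R)-1-[(tert-butyldimethylsilyl)oxy]propan-2-yl]-5-oxohexanal | O=C[C@@H](CCC(C)=O)[C@@H](C)CO[Si](C)(C)C(C)(C)C | intermediate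
7 | (R)-4-[(R)-1-[(tert-butyldimethylsilyl)oxy]propan-2-yl]cyclohex-2-en-1-one | O=C1C=C[C@@H](CC1)[C@@H](C)CO[Si](C)(C)C(C)(C)C | intermediate
8 | cyclobutene ketone: cis-bicyclo[4.2.0]oct-7-en-2-one, C11 ketone, C2=C9 bridge on C1/C10 anti to the C14 side chain | O=C1[C@@H](C=C2)[C@@H]2[C@@H](CC1)[C@@H](C)CO[Si](C)(C)C(C)(C)C | intermediate
9 | Mannich base: 8 with CH2NMe2 at C12 (C12 epimers) | O=C1[C@@H](C=C2)[C@@H]2[C@@H](CC1CN(C)C)[C@@H](C)CO[Si](C)(C)C(C)(C)C | intermediate
10 | ammonium iodide: 8 with CH2NMe3 iodide at C12 (C12 epimers) | O=C1[C@@H](C=C2)[C@@H]2[C@@H](CC1C[N+](C)(C)C)[C@@H](C)CO[Si](C)(C)C(C)(C)C.[I-] | intermediate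
11 | C12 methylene ketone | O=C1[C@@H](C=C2)[C@@H]2[C@@H](CC1=C)[C@@H](C)CO[Si](C)(C)C(C)(C)C | intermediate
12 | lithium C11=C12 enolate (methyl on C12) | [Li+].[O-]C=1[C@@H](C=C2)[C@@H]2[C@@H](CC=1C)[C@@H](C)CO[Si](C)(C)C(C)(C)C | intermediate
13 | methyl ketone, CH3-12 on the concave face (H12 cis to H1 and H10) | O=C1[C@@H](C=C2)[C@@H]2[C@@H](C[C@H]1C)[C@@H](C)CO[Si](C)(C)C(C)(C)C | intermediate
14 | C11 alcohol, OH-11 and CH3-12 cis on the concave face (H1, H10, H11, H12 all cis) | O[C@H]1[C@@H](C=C2)[C@@H]2[C@@H](C[C@H]1C)[C@@H](C)CO[Si](C)(C)C(C)(C)C | intermediate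
15 | C11 acetate of 14 | CC(=O)O[C@H]1[C@@H](C=C2)[C@@H]2[C@@H](C[C@H]1C)[C@@H](C)CO[Si](C)(C)C(C)(C)C | intermediate
16 | cis-dialdehyde (C2 and C9 formyl groups on C1 and C10) | CC(=O)O[C@H]1[C@@H](C=O)[C@@H](C=O)[C@@H](C[C@H]1C)[C@@H](C)CO[Si](C)(C)C(C)(C)C | intermediate
17 | tricyclic bis-acetal: ring B closed, C2 bonded to O16 (temporary tetrahydropyran, H2 cis to H1), C9 methyl acetal (anomers) | CC(=O)O[C@H]1[C@@H](C(OC)O[C@H]23)[C@@H]2[C@@H](C[C@H]1C)[C@@H](C)CO3 | intermediate
18 | hex-5-en-2-one | CC(=O)CCC=C | starting material
19 | 2-(trimethylsilyloxy)hexa-1,5-diene | C=C(O[Si](C)(C)C)CCC=C | intermediate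
20 | C9-alkylated acetal ketone: 17 with 2-oxohex-5-enyl in place of OMe, C8 trans to C11 | CC(=O)O[C@H]1[C@@H]([C@H](CC(=O)CCC=C)O[C@H]23)[C@@H]2[C@@H](C[C@H]1C)[C@@H](C)CO3 | intermediate
21 | diene alcohol: ring B with cis C2 isopropenyl and C9 2-oxohex-5-enyl arms, free C16–OH | CC(=O)O[C@H]1[C@@H]([C@H](CC(=O)CCC=C)O[C@@H]2C(C)=C)[C@@H]2[C@@H](C[C@H]1C)[C@@H](C)CO | intermediate
22 | tricyclic (Z)-oxonene alcohol: rings A, B, C closed, C3(CH3)=C4, C7 ketone, C11 acetate, free C16–OH | CC(=O)O[C@H]1[C@@H]([C@@H]3CC(=O)CC/C=C(C)\[C@H]2O3)[C@@H]2[C@@H](C[C@H]1C)[C@@H](C)CO | intermediate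
23 | CNP0288436.2 (1S,2S,3S,9S,10R,11R,12R,14S,15R in the numbering above) | CC(=O)O[C@H]1[C@@H]2[C@@H]3[C@@H](C[C@H]1C)[C@@H](C)CO[C@@]1(C)CCCC(=O)C[C@@H]2O[C@@H]31 | target

Total step count: 14. Longest linear sequence: 13 steps (steps 1–9 and 11–14).

Steps most likely to fail

Step 14. The masked C3 cation may lose a proton, which moves the alkene to the exocyclic or enol-ether position. It may also be intercepted across the ring by the C7 carbonyl oxygen faster than the seven-membered ring closes.
- The fallback replaces the cationic closure by a stereospecific epoxide opening. It sets out from 22 and comes back at 23.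
- Dimethyldioxirane in acetone should epoxidise C3=C4 from the open face of ring C, the face turned away from the C1–C10 bridge, to give the C3,C4-epoxide F1.
- Catalytic camphorsulfonic acid in CH2Cl2 should then let the C16 hydroxyl open the epoxide at the tertiary carbon C3 with inversion (7-exo). This closes ring D with the correct C3 configuration and leaves the 4-hydroxy tetracycle F2.
- 1,1'-Thiocarbonyldiimidazole converts it into the C4 imidazolylthiocarbonate F3.
- Bu3SnH with AIBN (Barton–McCombie deoxygenation) removes the C4 oxygen to give 23.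

Step 12. Two processes threaten it. The other C–O bond of the bicyclic acetal may ionise, which would open ring B. Alternatively the alkenyl group may be delivered internally from boron bound to O16 onto the concave face, with loss of facial control at C2.
- The fallback separates ring opening from C–C bond formation. It sets out from 20 and comes back at 21.
- Acetolysis (Ac2O, catalytic Sc(OTf)3, 0 °C) cleaves the internal acetal and caps O16, giving the C2,C16-diacetate F4.
- With O16 capped, Zn(C(CH3)=CH2)2 and Me3SiOTf in CH2Cl2 should deliver the isopropenyl group to the free oxocarbenium ion from the convex face, giving the C16 acetate F5.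
- Lipase-catalysed methanolysis (Candida antarctica lipase B, MeOH, t-BuOMe) removes only the unhindered primary acetate to give 21.

Step 13. The ruthenium alkylidene may fail to engage the hindered isopropenyl group next to C2, so that oligomerisation or alkene migration takes over.
- The fallback moves the metathesis to two monosubstituted alkenes. It sets out from 17 and comes back at 23.
- 2-(Trimethylsilyloxy)buta-1,3-diene under the conditions of step 11 gives the vinyl ketone acetal F6.
- Potassium penta-1,4-dien-2-yltrifluoroborate under the conditions of step 12 gives the triene alcohol F7.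
- Ring-closing metathesis now forms C5=C6 and leaves the 1,1-disubstituted C3 methylene untouched, giving the cyclic (Z)-enone F8.
- Conjugate reduction with [(Ph3P)CuH]6 gives the saturated ketone F9.
- The exocyclic alkene of F9 then undergoes the reaction of step 14, with the hydrogen atom going to the CH2 carbon and O16 to C3, to give 23.

Further compounds
F1 | step 14 | C3,C4-epoxide of 22 (oxygen on the face of ring C turned away from the C1–C10 bridge) | CC(=O)O[C@H]1[C@@H]([C@@H]3CC(=O)CC[C@H]4O[C@@]4(C)[C@H]2O3)[C@@H]2[C@@H](C[C@H]1C)[C@@H](C)CO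
F2 | step 14 | 4-hydroxy tetracycle (ring D closed, C4–OH anti to O16) | CC(=O)O[C@H]1[C@@H]2[C@@H]3[C@@H](C[C@H]1C)[C@@H](C)CO[C@@]1(C)[C@H](O)CCC(=O)C[C@@H]2O[C@@H]31
F3 | step 14 | C4 imidazolylthiocarbonate of F2 | CC(=O)O[C@H]1[C@@H]2[C@@H]3[C@@H](C[C@H]1C)[C@@H](C)CO[C@@]1(C)[C@H](OC(=S)n4ccnc4)CCC(=O)C[C@@H]2O[C@@H]31
F4 | step 12 | C2,C16-diacetate (ring B kept, C2 anomers) | CC(=O)O[C@H]1[C@@H]([C@H](CC(=O)CCC=C)OC2OC(C)=O)[C@@H]2[C@@H](C[C@H]1C)[C@@H](C)COC(C)=O
F5 | step 12 | C16 acetate of 21 | CC(=O)O[C@H]1[C@@H]([C@H](CC(=O)CCC=C)O[C@@H]2C(C)=C)[C@@H]2[C@@H](C[C@H]1C)[C@@H](C)COC(C)=O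
F6 | step 13 | vinyl ketone acetal (17 with 2-oxobut-3-enyl at C9) | CC(=O)O[C@H]1[C@@H]([C@H](CC(=O)C=C)O[C@H]23)[C@@H]2[C@@H](C[C@H]1C)[C@@H](C)CO3
F7 | step 13 | triene alcohol (C2 penta-1,4-dien-2-yl, free C16–OH) | CC(=O)O[C@H]1[C@@H]([C@H](CC(=O)C=C)O[C@@H]2C(=C)CC=C)[C@@H]2[C@@H](C[C@H]1C)[C@@H](C)CO
F8 | step 13 | cyclic (Z)-enone with exocyclic C3 methylene | CC(=O)O[C@H]1[C@@H]([C@@H]3CC(=O)/C=C\CC(=C)[C@H]2O3)[C@@H]2[C@@H](C[C@H]1C)[C@@H](C)CO
F9 | step 13 | saturated ring C ketone with exocyclic C3 methylene | CC(=O)O[C@H]1[C@@H]([C@@H]3CC(=O)CCCC(=C)[C@H]2O3)[C@@H]2[C@@H](C[C@H]1C)[C@@H](C)CO
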